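At early times no J stands in the flask, so G can go to Q and G2 while E dissolves with time constant τ = 11.5 h.

G 0.10 M; E 31 mM (held); time 50 h

    E ⇌ J, rate k1*(csat - [J]) (k1 = 0.00145 /min, csat = 31 mM)
    G → Q (k2 = 6.65 × 10⁻⁴ /min)
    J → X (k3 = 1.72 × 10⁻⁵ /min)
    2 G → G2 (k4 = 0.00596 /M/min)
    G + J → G.J (k5 = 0.0120 /M/min)

- in percentages every species weighs as the G in it: one G2 counts as two
- where a step has two of a species, its rate is k times that concentration squared, and two are used at each turn
- at the start none of J is dissolved
- run time (flask): 50 h

* how much G.J there is at 50 h, in percent of the G charged
* the change that raises the amount of G.J at 50 h, in percent of the G charged most ("none" if none brings more than 2 percentage points) (teal / red / none)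
* amount of G.J at 50 h, in percent of the G charged, after teal

- teal: doubling the saturation concentration of E, all else as stated
- red: doubling the transfer coefficient of step 1, all else as stated

This hand reckoning treats dissolving as a step in time: [J] is zero up to τ and csat after it. Each route of G then has a loss rate per G:

| Route of G | Loss per G, G as charged, J at csat |
|---|---|
| to Q | 6.65 × 10⁻⁴ /min |
| to G2 | 0.00119 /min |
| to G.J | 3.72 × 10⁻⁴ /min |

The last row is a pseudo-first-order constant, and it is slower than the first. Between them, the capture share f = 35.9% of G goes to G.J. Their sum is 0.00104 /min. The middle row is larger at the charge, but it falls with [G] and equals that sum at the crossover concentration Gc = 0.0870 M. Integrating the shares as G falls from [G] to nothing gives G.J = f·Gc·ln(1 + [G]/Gc).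

In this reckoning, Q and G2 leave 0.0381 M of G at τ, so the estimate for this flask is 11.3% of the charge as G.J. The same reckoning gives 17.4% for teal. Red, which doubles k1, puts τ at 5.75 h and gives 16.0%, less than teal.

The forecast gives 11.8%, chooses teal and puts it at 20.1%, higher than this reckoning, holding that “Doubling the saturation concentration doubles the J supply throughout”.

The simulation gives 11.9% and chooses teal, which gains 8.4 percentage points against 3.5 points for red and reaches 20.3%. The forecast stands.

With 0.40 M of G charged, the reckoning leaves the neighbour flask 0.0695 M of G at τ, below Gc; the rule gives 4.58%, and that flask reads 4.93%. The flask itself has not come to rest at 50.0 h: 2.7% of G remains, below Gc. The rule adds 0.967%, making 12.9%, and at 500 h G.J reads 12.8%. By then G reads 0%, while X has climbed from 0.00110 M to 0.0153 M.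

The rate constants stand for no real mixture, and the outcome is calculated.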